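## Retrosynthetic overview

1. Target 17 ⇐ global desilylation of the tris-silyl (2S)-flavanone 16.
2. 16 ⇐ C2–aryl disconnection: enantioselective palladium-catalysed conjugate arylation of the intact chromone 10 with catechol boronic acid 15. The only stereocentre and ring B arrive in one step, with no chalcone and no oxa-Michael closure.
3. 10 ⇐ 8-prenylchromone 8 by (E)-selective SeO2 allylic hydroxylation, then silylation; 8 ⇐ 7-hydroxychromone 4 by palladium-catalysed reverse O-prenylation, aromatic Claisen rearrangement to C8 and O-methylation.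
4. Ring order: no ring is constructed. Rings A and C are bought fused (chromone 4), ring B is bought (4-bromocatechol 11) and is attached in the penultimate step.

Assumption: the palladium/pyridine–oxazoline catalyst shows the same facial bias on chromone as on 3-substituted cyclohexenones, so the (R)-ligand delivers aryl to the Re face of C2 and gives the (2S)-flavanone; confirm by chiral HPLC/CD on the first run.

## Route

Step 1
Reactants: 1 2-methylbut-3-en-2-ol
Product: 3 tert-butyl 2-methylbut-3-en-2-yl carbonate, via lithium 2-methylbut-3-en-2-olate 2 (not isolated)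
Conditions: n-BuLi, THF, −78 → 0 °C; Boc2O, 0 °C → rt; H2O quench
Reagents that add atoms: di-tert-butyl dicarbonate CC(C)(C)OC(=O)OC(=O)OC(C)(C)C
Why: Alkoxide acylation (Boc transfer): the lithium alkoxide of the tertiary alcohol attacks Boc2O irreversibly and gives the mixed carbonate that zerovalent palladium ionises easily.

Step 2
Reactants: 4 7-hydroxy-4H-chromen-4-one; 3 tert-butyl 2-methylbut-3-en-2-yl carbonate
Product: 5 7-[(2-methylbut-3-en-2-yl)oxy]-4H-chromen-4-one
Conditions: Pd(PPh3)4 (2 mol%), THF, 0 °C → rt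
Reagents that add atoms: none
Why: Decarboxylative Tsuji–Trost O-allylation: zerovalent palladium ionises the tertiary carbonate, the released tert-butoxide deprotonates the acidic 7-OH, and the phenoxide attacks the more substituted allyl terminus under kinetic control to give the tertiary (reverse-prenyl) ether.

Step 3
Reactants: 5 7-[(2-methylbut-3-en-2-yl)oxy]-4H-chromen-4-one
Product: 7 7-hydroxy-8-(3-methylbut-2-en-1-yl)-4H-chromen-4-one, via cyclohexadienone tautomer 6 (not isolated)
Conditions: PhNEt2, 130 °C, Ar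
Reagents that add atoms: none
Why: Aromatic Claisen rearrangement ([3,3]-sigmatropic shift, then tautomerisation): the tertiary ether rearranges at moderate temperature, and migration goes to C8 because the C7–C8 bond has the higher double-bond character (as in 2-naphthyl and 7-oxycoumarin ethers), giving the linear prenyl group.

Step 4
Reactants: 7 7-hydroxy-8-(3-methylbut-2-en-1-yl)-4H-chromen-4-one
Product: 8 7-methoxy-8-(3-methylbut-2-en-1-yl)-4H-chromen-4-one
Conditions: MeI, K2CO3, acetone, 50 °C
Reagents that add atoms: iodomethane CI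
Why: Williamson ether synthesis: SN2 O-methylation of the only acidic site, the 7-phenoxide.

Step 5
Reactants: 8 7-methoxy-8-(3-methylbut-2-en-1-yl)-4H-chromen-4-one
Product: 9 8-[(2E)-4-hydroxy-3-methylbut-2-en-1-yl]-7-methoxy-4H-chromen-4-one
Conditions: SeO2 (0.3 equiv), t-BuOOH (3 equiv), salicylic acid (10 mol%), CH2Cl2, 0 °C → rt
Reagents that add atoms: selenium dioxide O=[Se]=O; tert-butyl hydroperoxide CC(C)(C)OO
Why: Riley allylic oxidation in its catalytic SeO2/t-BuOOH form: an ene reaction at the more substituted alkene terminus followed by a [2,3]-sigmatropic shift hydroxylates the (E)-methyl group selectively, which sets the (E) geometry and leaves the benzylic CH2 and the electron-poor chromone untouched.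

Step 6
Reactants: 9 8-[(2E)-4-hydroxy-3-methylbut-2-en-1-yl]-7-methoxy-4H-chromen-4-one
Product: 10 8-[(2E)-4-{[tert-butyl(dimethyl)silyl]oxy}-3-methylbut-2-en-1-yl]-7-methoxy-4H-chromen-4-one
Conditions: TBSCl, imidazole, CH2Cl2, rt
Reagents that add atoms: tert-butyldimethylsilyl chloride CC(C)(C)[Si](C)(C)Cl
Why: Imidazole-promoted O-silylation of the primary allylic alcohol keeps it from being oxidised by, or coordinating to, the cationic palladium catalyst of step 9.

Step 7
Reactants: 11 4-bromobenzene-1,2-diol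
Product: 12 4-bromo-1,2-bis{[tert-butyl(dimethyl)silyl]oxy}benzene
Conditions: TBSCl, imidazole, DMF, rt
Reagents that add atoms: tert-butyldimethylsilyl chloride CC(C)(C)[Si](C)(C)Cl
Why: Imidazole-promoted bis-O-silylation masks the catechol with groups that survive organolithium chemistry and come off with fluoride at the end.

Step 8
Reactants: 12 4-bromo-1,2-bis{[tert-butyl(dimethyl)silyl]oxy}benzene
Product: 15 (3,4-bis{[tert-butyl(dimethyl)silyl]oxy}phenyl)boronic acid, via aryllithium 13 (not isolated), via lithium aryl(triisopropoxy)borate 14 (not isolated)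
Conditions: n-BuLi, THF, −78 °C; B(OiPr)3, −78 °C → rt; 1 M HCl, 0 °C
Reagents that add atoms: triisopropyl borate CC(C)OB(OC(C)C)OC(C)C; water O
Why: Bromine–lithium exchange, electrophilic borylation and hydrolysis: the lithium sits meta/para to the silyloxy groups, so no retro-Brook silyl migration can occur, and the ate complex hydrolyses to the boronic acid under brief mild acid.

Step 9
Reactants: 10 8-[(2E)-4-{[tert-butyl(dimethyl)silyl]oxy}-3-methylbut-2-en-1-yl]-7-methoxy-4H-chromen-4-one; 15 (3,4-bis{[tert-butyl(dimethyl)silyl]oxy}phenyl)boronic acid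
Product: 16 (2S)-2-(3,4-bis{[tert-butyl(dimethyl)silyl]oxy}phenyl)-8-[(2E)-4-{[tert-butyl(dimethyl)silyl]oxy}-3-methylbut-2-en-1-yl]-7-methoxy-2,3-dihydro-4H-chromen-4-one
Conditions: Pd(OCOCF3)2 (10 mol%), (R)-t-BuPyOx (12 mol%), NH4PF6 (30 mol%), H2O (5 equiv), ClCH2CH2Cl, 60 °C
Reagents that add atoms: none
Why: Enantioselective conjugate (1,4-) addition of an arylboronic acid under cationic divalent palladium with the ligand (R)-4-tert-butyl-2-(pyridin-2-yl)-4,5-dihydro-1,3-oxazole: transmetalation gives an aryl–palladium species that inserts the chromone C2=C3 bond with the aryl group delivered to the Re face of C2 (steered by the tert-butyl group), and water then protonates C3, releasing the (2S)-flavanone with no redox change at the metal.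

Step 10
Reactants: 16 (2S)-2-(3,4-bis{[tert-butyl(dimethyl)silyl]oxy}phenyl)-8-[(2E)-4-{[tert-butyl(dimethyl)silyl]oxy}-3-methylbut-2-en-1-yl]-7-methoxy-2,3-dihydro-4H-chromen-4-one
Product: 17 (2S)-2-(3,4-dihydroxyphenyl)-8-[(2E)-4-hydroxy-3-methylbut-2-en-1-yl]-7-methoxy-2,3-dihydro-4H-chromen-4-one
Conditions: TBAF, AcOH (1:1), THF, 0 °C → rt
Reagents that add atoms: none
Why: Fluoride-mediated desilylation with acetic acid buffering: Si–F bond formation cleaves both aryl silyl ethers and the primary allylic silyl ether, and the near-neutral medium prevents phenoxide-triggered ring opening to the chalcone, so C2 is not racemised and the allylic alcohol is not ionised.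

## Compound list

1 | 2-methylbut-3-en-2-ol | C=CC(C)(C)O | starting material
2 | lithium 2-methylbut-3-en-2-olate | [Li+].[O-]C(C)(C)C=C | intermediate (not isolated)
3 | tert-butyl 2-methylbut-3-en-2-yl carbonate | C=CC(C)(C)OC(=O)OC(C)(C)C | intermediate
4 | 7-hydroxy-4H-chromen-4-one | O=c1ccoc2cc(O)ccc12 | starting material
5 | 7-[(2-methylbut-3-en-2-yl)oxy]-4H-chromen-4-one | O=c1ccoc2cc(OC(C)(C)C=C)ccc12 | intermediate
6 | 8-(3-methylbut-2-en-1-yl)-8H-chromene-4,7-dione (racemic cyclohexadienone tautomer) | O=C1C=CC2=C(OC=CC2=O)C1CC=C(C)C | intermediate (not isolated)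
7 | 7-hydroxy-8-(3-methylbut-2-en-1-yl)-4H-chromen-4-one | O=c1ccoc2c(CC=C(C)C)c(O)ccc12 | intermediate
8 | 7-methoxy-8-(3-methylbut-2-en-1-yl)-4H-chromen-4-one | O=c1ccoc2c(CC=C(C)C)c(OC)ccc12 | intermediate
9 | 8-[(2E)-4-hydroxy-3-methylbut-2-en-1-yl]-7-methoxy-4H-chromen-4-one | O=c1ccoc2c(C/C=C(\C)CO)c(OC)ccc12 | intermediate
10 | 8-[(2E)-4-{[tert-butyl(dimethyl)silyl]oxy}-3-methylbut-2-en-1-yl]-7-methoxy-4H-chromen-4-one | O=c1ccoc2c(C/C=C(\C)CO[Si](C)(C)C(C)(C)C)c(OC)ccc12 | intermediate
11 | 4-bromobenzene-1,2-diol | Oc1ccc(Br)cc1O | starting material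
12 | 4-bromo-1,2-bis{[tert-butyl(dimethyl)silyl]oxy}benzene | CC(C)(C)[Si](C)(C)Oc1ccc(Br)cc1O[Si](C)(C)C(C)(C)C | intermediate
13 | (3,4-bis{[tert-butyl(dimethyl)silyl]oxy}phenyl)lithium | [Li]c1ccc(O[Si](C)(C)C(C)(C)C)c(O[Si](C)(C)C(C)(C)C)c1 | intermediate (not isolated)
14 | lithium (3,4-bis{[tert-butyl(dimethyl)silyl]oxy}phenyl)tri(propan-2-yloxy)borate | [Li+].CC(C)O[B-](OC(C)C)(OC(C)C)c1ccc(O[Si](C)(C)C(C)(C)C)c(O[Si](C)(C)C(C)(C)C)c1 | intermediate (not isolated)
15 | (3,4-bis{[tert-butyl(dimethyl)silyl]oxy}phenyl)boronic acid | OB(O)c1ccc(O[Si](C)(C)C(C)(C)C)c(O[Si](C)(C)C(C)(C)C)c1 | intermediate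
16 | (2S)-2-(3,4-bis{[tert-butyl(dimethyl)silyl]oxy}phenyl)-8-[(2E)-4-{[tert-butyl(dimethyl)silyl]oxy}-3-methylbut-2-en-1-yl]-7-methoxy-2,3-dihydro-4H-chromen-4-one | COc1ccc2c(c1C/C=C(\C)CO[Si](C)(C)C(C)(C)C)O[C@H](c1ccc(O[Si](C)(C)C(C)(C)C)c(O[Si](C)(C)C(C)(C)C)c1)CC2=O | intermediate
17 | (2S)-2-(3,4-dihydroxyphenyl)-8-[(2E)-4-hydroxy-3-methylbut-2-en-1-yl]-7-methoxy-2,3-dihydro-4H-chromen-4-one | COc1ccc2c(c1C/C=C(\C)CO)O[C@H](c1ccc(O)c(O)c1)CC2=O | target

## Step count and risk

Total step count: 10.
Longest linear sequence: 8 steps (steps 1, 2, 3, 4, 5, 6, 9, 10, counted from 2-methylbut-3-en-2-ol; 7 steps from 7-hydroxychromone 4). The boronic acid branch (steps 7, 8) joins at step 9.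

Three steps most likely to fail:

**Step 9 (enantioselective conjugate arylation).** The electron-rich boronic acid may protodeboronate, the 7-methoxy group lowers the electrophilicity of the chromone, and the enantiomeric excess or facial sense may fall short. The fallback replaces asymmetric catalysis by a kinetic resolution. It sets out from 10 and 15, which are joined with an achiral catalyst (Pd(OCOCF3)2, 2,2'-bipyridine, H2O, ClCH2CH2Cl, 60 °C) to give the racemic tris-silyl flavanone F1. F1 is then submitted to asymmetric transfer hydrogenation run as a kinetic resolution (RuCl[(R,R)-TsDPEN](p-cymene), HCO2H/Et3N, EtOAc, rt, stopped near 52% conversion). The (2R)-ketone is reduced quickly to the cis-(2R,4R)-flavan-4-ol F2, which is removed by chromatography. The unreacted (2S)-ketone is 16, where the route resumes at step 10.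

**Step 3 (Claisen rearrangement).** Risks are the C6 regioisomer, thermal loss of isoprene back to 4, and abnormal Claisen products. The fallback replaces the sigmatropic route by cross-coupling and also bypasses steps 1, 2 and 4. It sets out from 4, which is iodinated at C8 (I2, HIO3, aqueous EtOH, rt) to 7-hydroxy-8-iodo-4H-chromen-4-one F3. F3 is O-methylated (MeI, K2CO3, acetone) to 8-iodo-7-methoxy-4H-chromen-4-one F4. F4 is Stille-coupled with commercial tributyl(3-methylbut-2-en-1-yl)stannane (Pd(PPh3)4, DMF, 90 °C) to give the linear prenyl arene 8, where the route resumes at step 5.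

**Step 5 (SeO2 allylic hydroxylation).** Risks are moderate conversion and over-oxidation to the enal. The fallback replaces allylic oxidation by olefin metathesis. It sets out from 8, which undergoes cross-metathesis with methacrolein (second-generation Hoveyda–Grubbs catalyst, CH2Cl2, 40 °C). This exchanges the isopropylidene terminus for the thermodynamically favoured (E)-enal and gives (2E)-4-(7-methoxy-4-oxo-4H-chromen-8-yl)-2-methylbut-2-enal F5 with loss of 2-methylpropene. Chemoselective Luche reduction of the aldehyde (NaBH4, CeCl3·7H2O, MeOH, −78 °C) then gives 9, where the route resumes at step 6.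

Further compounds
F1 | step 9 | rac-2-(3,4-bis{[tert-butyl(dimethyl)silyl]oxy}phenyl)-8-[(2E)-4-{[tert-butyl(dimethyl)silyl]oxy}-3-methylbut-2-en-1-yl]-7-methoxy-2,3-dihydro-4H-chromen-4-one | COc1ccc2c(c1C/C=C(\C)CO[Si](C)(C)C(C)(C)C)OC(c1ccc(O[Si](C)(C)C(C)(C)C)c(O[Si](C)(C)C(C)(C)C)c1)CC2=O
F2 | step 9 | (2R,4R)-2-(3,4-bis{[tert-butyl(dimethyl)silyl]oxy}phenyl)-8-[(2E)-4-{[tert-butyl(dimethyl)silyl]oxy}-3-methylbut-2-en-1-yl]-7-methoxy-3,4-dihydro-2H-chromen-4-ol | COc1ccc2c(c1C/C=C(\C)CO[Si](C)(C)C(C)(C)C)O[C@@H](c1ccc(O[Si](C)(C)C(C)(C)C)c(O[Si](C)(C)C(C)(C)C)c1)C[C@H]2O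
F3 | step 3 | 7-hydroxy-8-iodo-4H-chromen-4-one | O=c1ccoc2c(I)c(O)ccc12
F4 | step 3 | 8-iodo-7-methoxy-4H-chromen-4-one | O=c1ccoc2c(I)c(OC)ccc12
F5 | step 5 | (2E)-4-(7-methoxy-4-oxo-4H-chromen-8-yl)-2-methylbut-2-enal | O=c1ccoc2c(C/C=C(\C)C=O)c(OC)ccc12
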